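## Structural features

The target is a flavone: a benzo ring A and a 4-pyranone ring C fused through C4a–C8a, with a 4-hydroxyphenyl ring B on C2 (chromone atoms carry unprimed locants, the pyrrolidine atoms N1' and C2'–C5' primed ones). Every carbon of ring A is substituted: hydroxyls on C5 and C7, a methoxy group on C6 between them, and on C8 the C2' carbon of an N-methylpyrrolidine. C2' is the only stereocenter and has the (R) configuration. It is benzylic, bound to N1' and has no stereogenic neighbour, so its configuration must come from an enantioselective step or from the chiral pool. The C2'–N1' bond is the fragile element: ring A has oxygen on both ortho carbons (C7, C8a) and on the para carbon (C5), so acid or heat can ionise the bond through an ortho-quinone methide and racemise C2', above all while an ortho hydroxyl is free. Further constraints are the basic tertiary amine (it binds Lewis acids and ruthenium carbenes), the need to free three hydroxyls while the C6 methyl ether stays, and the need for O8a rather than O5 to become O1 of ring C. The real difficulty is therefore a hexasubstituted ring A with a fixed oxygen pattern joined to an enantiopure 2-arylpyrrolidine. The key step uses the fact that C2' bears N1', C3' and the ring A carbon C8, and that C8 has the oxygen-bearing C8a next to it. This is the substitution pattern of a salicylaldehyde borono-Mannich product, and the same free C8a hydroxyl later closes ring C.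

## Logic of the disconnections

**18 to 17.** The three O–benzyl bonds on O5, O7 and the ring B oxygen are cut. Benzyl ethers distinguish these hydroxyls from the C6 methoxy group and can be removed at room temperature without acid, which protects C2'. The forward step must stop before the benzylic C2'–N1' bond or the C2=C3 bond is reduced.

**17 to 16, then to 14 and 15.** O1–C2 is cut first (cyclodehydration), then C2–C3 (enolate aroylation). Ring B and C2 then come from the acid chloride 15, and C3 and C4 from the acetyl group of 14. The demand on 14 is that O8a is the only free hydroxyl next to the acetyl group: with O5 benzylated, ring C can close in one direction only.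

**14 to 13.** The C4–C4a bond is cut. C4a is the only unsubstituted carbon of ring A and lies ortho to the free hydroxyl, so an electrophilic acetylation has no regiochemical choice. The forward step must tolerate two benzyl ethers and the amine.

**13 to 12, then to 10 (through 11).** A C3'=C4' double bond is introduced retrosynthetically and cut by ring-closing metathesis. The pyrrolidine is thereby traced to an acyclic diene whose two alkenes sit on N1' and on C2'. The demands are a masked amine lone pair during metathesis and a saturation method that spares benzyl ethers and the benzylic C–N bond.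

**10 to 7, 8 and 9.** N1'–C2' and C2'–C3' are cut at the stereocenter. Three simple components result: the aldehyde 7 (its carbonyl carbon becomes C2'), the secondary amine 8 (N1', its methyl group, C5' and C4') and the vinylboron reagent 9 (C3'). The forward step must be enantioselective and must deliver the vinyl group only to the iminium ion next to the C8a hydroxyl. 9 is an acyclic boronic ester so that a chiral diol can exchange onto boron.

**7 to 6.** The bond between C8 and the formyl carbon is cut. In 6 the two positions ortho to the hydroxyl are equivalent and the para position is blocked, so ortho-formylation gives a single product, with the hydroxyl that directs it becoming O8a.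

**6 to 4 (through 5).** The C8a–O bond is traced to an aryl–CHO bond by an oxidative aryl migration. This converts a benzoic acid oxidation pattern into the 1,2,3,5-tetraoxygenated arene that is otherwise hard to buy.

**4 to 3, 2 and 1.** Oxidation-level changes and the O–benzyl bonds are undone. 1 already has the methoxy group flanked by two equivalent hydroxyls (the future O5 and O7), so no selective methylation is needed anywhere.

## Other disconnections considered

**Alternative 1:** The cut goes through ring A itself (C7–C8, C4a–C8a and C6–C7), so that the arene is assembled around a pyrrolidine that already carries C2'.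
- Forward key step: the siloxyalkyne A2 would be made from D-proline A4 by N-protection, esterification and ynolate (Kowalski-type) homologation with O-silylation, and heated with the cyclobutenone A3. Electrocyclic opening of A3 to a vinylketene, [2+2] cycloaddition with the alkyne, a second 4π opening and a 6π closure would give the pentasubstituted phenol A1.
- In its favour: C2' comes from the chiral pool, so no enantioselective step is needed. The C8–C2' bond never has to be formed on a crowded arene. The four ring A oxygens would emerge regiodefined and already differentiated (free C7–OH, silyl on O8a, ethyl on O5, methyl on O6). No catalyst is required.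
- Against it here: the (R) configuration requires the unnatural D-amino acid. A3 is not a catalogue compound and needs its own preparation from a squarate ester. The 4-alkoxy group on the cyclobutenone makes the thermal cascade less predictable than in the parent cases. After A1 the route would still need protection of O7, desilylation of O8a, the same C4a acylation and ring C annulation as the chosen plan, reduction of the carbamate to N-methyl before the chromone carbonyl exists, and finally cleavage of an ethyl ether on O5 beside the methyl ether on O6.
- Comparison: on structure the two plans are equals, since both deliver a ring A in which only O8a is free for the annulation. On stereochemical certainty Alternative 1 is the better plan, because its stereocenter is bought and not induced. On mechanism the chosen plan rests on one polar three-component step of a known class, the alternative on a four-stage pericyclic cascade at elevated temperature. On step economy the chosen plan is shorter, because two fragments must be built before the alternative's key step and more protecting-group changes follow it.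

**Alternative 2:** Only N1'–C2' is cut, and the chain C2'–C5' is attached to C8 beforehand.
- Forward key step: the racemic benzylic alcohol A6 would come from aldehyde 7 by addition of a three-carbon organometallic carrying the Boc-protected nitrogen. A chiral phosphoric acid would dehydrate A6 to the ortho-quinone methide across C8a–C8–C2', and 5-exo addition of the carbamate nitrogen within the chiral ion pair would give A5.
- In its favour: ring and stereocenter form together. The step is enantioconvergent, since both enantiomers of A6 pass through the same planar intermediate. It uses the same C8a hydroxyl and the same aldehyde 7, and needs neither ruthenium nor a diimide reduction.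
- Against it here: the quinone methide is stabilised by the benzyloxy groups on C5 and C7 and flanked by the C7 substituent. It should be long-lived and only loosely paired with the phosphate, which is the situation in which such catalysts control the face least well. A5 keeps the free C8a hydroxyl and a benzylic C–N bond and could re-ionise under the same acid, so the stereocenter would be formed reversibly. The carbamate is a weak nucleophile. The organometallic with an N–H carbamate needs double metalation or an extra protecting group. The Boc group must afterwards be reduced to N-methyl with a hydride at elevated temperature.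
- Comparison: from 7 to 13 both plans need three operations (addition, cyclisation and carbamate reduction against three-component coupling, metathesis and diimide reduction), so on step economy the alternative is the equal of the chosen plan. On operational simplicity (no transition metal) it is the better one. On structure both exploit the same ortho hydroxyl. The chosen plan is preferred on mechanism: its stereocenter is set in an irreversible C–C bond formation, whereas the alternative sets it in a C–N bond formation that the acid catalyst can also undo.

**Alternative 3:** This cut concerns ring C only and is compatible with the chosen key step. C2=C3 is disconnected, leading to the phosphorane A8, in which O8a carries the 4-benzyloxybenzoyl group and the C4a acyl group is an acylmethylene ylide.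
- Forward key step: on heating, the ylide carbon would add to the ester carbonyl and the oxaphosphetane would collapse to A7, which is the same compound as 17.
- In its favour: the closure is neutral, so neither the benzyl ethers nor the C2'–N1' bond meets acid. Only O8a carries the ester, so the ring can close one way only. The pyranone forms at the right oxidation level without a dehydration.
- Against it here: A8 would have to be made from 14 by O-aroylation with 15, halogenation of the acetyl methyl group and displacement by a triarylphosphine. An α-halo ketone in the same molecule as N1' invites quaternisation of the tertiary amine. The sequence takes three to four operations where steps 10 and 11 take two. It produces a stoichiometric phosphine oxide, and an ester carbonyl is a poor Wittig acceptor that needs prolonged heating.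
- Comparison: on structure both closures lead to the same compound with the same regiochemical guarantee, so they are equals. On mildness toward the benzyl ethers and the C2'–N1' bond the Wittig closure is the better one. On compatibility with the amine and on step economy the acyl-transfer and cyclodehydration sequence is better.

Key step: step 6

Remark on the chemistry: which antipode of the diol catalyst leads to (R)-10 is assumed to be settled in a first run; the (R)-diol is written in step 6 and its mirror image is used if the sense of induction is the opposite.

## Route

Step 1
Reactants: 1 3,5-dihydroxy-4-methoxybenzoic acid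
Product: 2 benzyl 3,5-bis(benzyloxy)-4-methoxybenzoate
Conditions: BnBr (3.3 equiv), K2CO3 (4 equiv), DMF, 60 °C
Reagents that add atoms: benzyl bromide, BrCc1ccccc1
Why: Williamson etherification of both phenols and SN2 alkylation of the carboxylate run together under carbonate in DMF. The aryl methyl ether is inert, and the ester is reduced in step 2, so no selectivity between the acidic sites is needed.

Step 2
Reactants: 2 benzyl 3,5-bis(benzyloxy)-4-methoxybenzoate
Product: 3 [3,5-bis(benzyloxy)-4-methoxyphenyl]methanol
Conditions: LiAlH4 (1.2 equiv), THF, 0 °C → rt; aq. NaOH work-up
Reagents that add atoms: none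
Why: Hydride reduction of the ester to the primary benzylic alcohol; aryl benzyl ethers are stable to LiAlH4, and the benzyl alcohol released from the ester is removed by chromatography.

Step 3
Reactants: 3 [3,5-bis(benzyloxy)-4-methoxyphenyl]methanol
Product: 4 3,5-bis(benzyloxy)-4-methoxybenzaldehyde
Conditions: TEMPO (10 mol %), PhI(OAc)2 (1.1 equiv), CH2Cl2, rt
Reagents that add atoms: none
Why: Oxoammonium-mediated (TEMPO) oxidation of a primary benzylic alcohol stops at the aldehyde under neutral conditions and does not touch benzyl ethers.

Step 4
Reactants: 4 3,5-bis(benzyloxy)-4-methoxybenzaldehyde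
Product: 6 3,5-bis(benzyloxy)-4-methoxyphenol, via aryl formate 5 (not isolated)
Conditions: mCPBA (1.3 equiv), CH2Cl2, 0 °C → rt; NaHCO3 wash; crude in MeOH, K2CO3 (cat.), rt
Reagents that add atoms: 3-chloroperoxybenzoic acid (mCPBA), OOC(=O)c1cccc(Cl)c1
Why: Baeyer–Villiger oxidation: in the Criegee intermediate the electron-rich aryl group (para-methoxy) migrates in preference to hydrogen to give formate 5, which mild methanolysis cleaves to the phenol. A peracid is used because a Dakin reaction with alkaline peroxide needs a free ortho or para hydroxyl, which 4 lacks.

Step 5
Reactants: 6 3,5-bis(benzyloxy)-4-methoxyphenol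
Product: 7 4,6-bis(benzyloxy)-2-hydroxy-5-methoxybenzaldehyde
Conditions: MgCl2 (2 equiv), Et3N (4 equiv), (CH2O)n (6 equiv), MeCN, reflux
Reagents that add atoms: paraformaldehyde (reacts as formaldehyde), C=O
Why: Magnesium-mediated ortho-formylation (Casnati–Skattebøl reaction): the magnesium phenoxide delivers formaldehyde to the ortho carbon, and a second formaldehyde oxidises the benzylic alkoxide to the aldehyde. The two ortho positions of 6 are equivalent and the para position is blocked, so one regioisomer results, and the hydroxyl next to the new aldehyde is the future O8a.

Step 6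
Reactants: 7 4,6-bis(benzyloxy)-2-hydroxy-5-methoxybenzaldehyde; 8 N-methylallylamine (N-methylprop-2-en-1-amine); 9 dibutyl vinylboronate (dibutyl ethenylboronate)
Product: 10 3,5-bis(benzyloxy)-4-methoxy-2-{(1R)-1-[methyl(prop-2-en-1-yl)amino]prop-2-en-1-yl}phenol
Conditions: 7, 8 (1.2 equiv), 4 Å MS, toluene, rt; then 9 (1.5 equiv), (R)-3,3'-Br2-BINOL (20 mol %), 0 °C → rt
Reagents that add atoms: none
Why: This is a Petasis borono-Mannich reaction in its diol-catalysed enantioselective form, a reaction type known for salicylaldehydes with secondary amines and alkenylboronates. Aldehyde 7 and amine 8 condense to an iminium phenoxide, which forms N1'–C2'; ester 9 exchanges butoxy groups for the chiral binaphthol, and the C8a phenoxide adds to boron to give a tetracoordinate boronate held next to the iminium carbon. The vinyl group then migrates from boron to that carbon within this cyclic array and forms C2'–C3' irreversibly. No ring is closed. The new stereocenter C2' is controlled by the chiral diol on boron, which shields one face of the iminium ion. The step needs vinyl transfer only to the iminium ion next to the hydroxyl and a slow uncatalysed pathway: the free C8a–OH secures the first, and the acyclic butyl ester (which, unlike a pinacol ester, hands its boron over to the diol) together with low temperature and sieves secures the second. The benzyl ethers keep O5 and O7 from competing for boron.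

Step 7
Reactants: 10 3,5-bis(benzyloxy)-4-methoxy-2-{(1R)-1-[methyl(prop-2-en-1-yl)amino]prop-2-en-1-yl}phenol
Product: 12 (2R)-2-[2,4-bis(benzyloxy)-6-hydroxy-3-methoxyphenyl]-1-methyl-2,5-dihydro-1H-pyrrol-1-ium 4-methylbenzenesulfonate, via diene tosylate salt 11 (not isolated)
Conditions: TsOH·H2O (1.05 equiv), CH2Cl2, rt; second-generation Grubbs catalyst RuCl2(H2IMes)(PCy3)(=CHPh) (5 mol %), 40 °C
Reagents that add atoms: p-toluenesulfonic acid, Cc1ccc(S(=O)(=O)O)cc1
Why: Ring-closing olefin metathesis of a 1,6-diene to a five-membered ring with loss of ethene; protonation of N1' keeps the amine from binding the ruthenium carbene, and the free phenol is tolerated. C2' is not involved, and isolation as the salt protects the 3-pyrroline from air oxidation to the pyrrole.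

Step 8
Reactants: 12 (2R)-2-[2,4-bis(benzyloxy)-6-hydroxy-3-methoxyphenyl]-1-methyl-2,5-dihydro-1H-pyrrol-1-ium 4-methylbenzenesulfonate
Product: 13 3,5-bis(benzyloxy)-4-methoxy-2-[(2R)-1-methylpyrrolidin-2-yl]phenol
Conditions: 2-nitrobenzenesulfonyl hydrazide (6 equiv), Et3N (12 equiv), CH2Cl2, rt; aq. NaHCO3
Reagents that add atoms: none
Why: Diimide, released from the sulfonyl hydrazide by triethylamine at room temperature, transfers two hydrogens to the unhindered cis C3'=C4' bond in a concerted syn fashion. It does not hydrogenolyse benzyl ethers or the benzylic C2'–N1' bond, which a palladium-catalysed hydrogenation at this stage would endanger; the base also liberates the free amine.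

Step 9
Reactants: 13 3,5-bis(benzyloxy)-4-methoxy-2-[(2R)-1-methylpyrrolidin-2-yl]phenol
Product: 14 1-{4,6-bis(benzyloxy)-2-hydroxy-5-methoxy-3-[(2R)-1-methylpyrrolidin-2-yl]phenyl}ethan-1-one
Conditions: BF3·OEt2 (3.5 equiv), CH2Cl2, 0 °C; Ac2O (2.5 equiv), 0 °C → rt; then aq. NaOAc, MeOH, 40 °C
Reagents that add atoms: acetic anhydride, CC(=O)OC(C)=O
Why: Friedel–Crafts acetylation at C4a, the only unsubstituted ring carbon, which is activated by the ortho hydroxyl and by the ortho and para benzyloxy groups; the work-up hydrolyses the boron chelate of the product and any aryl acetate. BF3 is added first so that N1' is complexed and not acylated, and the temperature is kept low to spare the C5 benzyl ether.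

Step 10
Reactants: 14 1-{4,6-bis(benzyloxy)-2-hydroxy-5-methoxy-3-[(2R)-1-methylpyrrolidin-2-yl]phenyl}ethan-1-one; 15 4-(benzyloxy)benzoyl chloride
Product: 16 1-{4,6-bis(benzyloxy)-2-hydroxy-5-methoxy-3-[(2R)-1-methylpyrrolidin-2-yl]phenyl}-3-[4-(benzyloxy)phenyl]propane-1,3-dione
Conditions: LiN(SiMe3)2 (4 equiv), THF, −78 → −10 °C; 15 (1.1 equiv), −78 °C → rt; aq. NH4Cl
Reagents that add atoms: none
Why: Directed Claisen condensation in the Baker–Venkataraman manner: excess amide base forms the phenoxide and the methyl ketone enolate, which is C-aroylated by 15 (any aryl ester formed first rearranges to the same diketone by intramolecular acyl transfer under the base). The benzylic C2'–H is far less acidic than the acetyl group, so the stereocenter is not touched.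

Step 11
Reactants: 16 1-{4,6-bis(benzyloxy)-2-hydroxy-5-methoxy-3-[(2R)-1-methylpyrrolidin-2-yl]phenyl}-3-[4-(benzyloxy)phenyl]propane-1,3-dione
Product: 17 5,7-bis(benzyloxy)-2-[4-(benzyloxy)phenyl]-6-methoxy-8-[(2R)-1-methylpyrrolidin-2-yl]-4H-chromen-4-one
Conditions: H2SO4 (1.5 equiv), AcOH, 50 °C; aq. NaHCO3
Reagents that add atoms: none
Why: Acid-catalysed cyclodehydration: the C8a hydroxyl adds to the carbonyl next to ring B (O1–C2, six-membered hemiketal) and loss of water gives C2=C3. Only O8a is free, O5 being benzylated, so ring C can close in one direction only; the temperature is kept moderate so that the protonated C2'–N1' bond is not heated more than needed.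

Step 12
Reactants: 17 5,7-bis(benzyloxy)-2-[4-(benzyloxy)phenyl]-6-methoxy-8-[(2R)-1-methylpyrrolidin-2-yl]-4H-chromen-4-one
Product: 18 5,7-dihydroxy-2-(4-hydroxyphenyl)-6-methoxy-8-[(2R)-1-methylpyrrolidin-2-yl]-4H-chromen-4-one
Conditions: H2 (1 atm), Pd/C (10 % Pd on carbon), THF–MeOH, rt
Reagents that add atoms: none
Why: Hydrogenolysis of the three aryl benzyl ethers on palladium under neutral conditions at room temperature; the C6 methyl ether is inert. Aryl benzyl ethers should be cleaved faster than the ring benzylic C–N bond or the chromone C2=C3 bond, so the reaction is stopped after uptake of three equivalents of hydrogen.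

## Compound list

1 | 3,5-dihydroxy-4-methoxybenzoic acid | COc1c(O)cc(C(=O)O)cc1O | starting material
2 | benzyl 3,5-bis(benzyloxy)-4-methoxybenzoate | COc1c(OCc2ccccc2)cc(C(=O)OCc2ccccc2)cc1OCc1ccccc1 | intermediate
3 | [3,5-bis(benzyloxy)-4-methoxyphenyl]methanol | COc1c(OCc2ccccc2)cc(CO)cc1OCc1ccccc1 | intermediate
4 | 3,5-bis(benzyloxy)-4-methoxybenzaldehyde | COc1c(OCc2ccccc2)cc(C=O)cc1OCc1ccccc1 | intermediate
5 | 3,5-bis(benzyloxy)-4-methoxyphenyl formate | COc1c(OCc2ccccc2)cc(OC=O)cc1OCc1ccccc1 | intermediate
6 | 3,5-bis(benzyloxy)-4-methoxyphenol | COc1c(OCc2ccccc2)cc(O)cc1OCc1ccccc1 | intermediate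
7 | 4,6-bis(benzyloxy)-2-hydroxy-5-methoxybenzaldehyde | O=Cc1c(O)cc(OCc2ccccc2)c(OC)c1OCc1ccccc1 | intermediate
8 | N-methylallylamine | CNCC=C | starting material
9 | dibutyl vinylboronate | C=CB(OCCCC)OCCCC | starting material
10 | 3,5-bis(benzyloxy)-4-methoxy-2-{(1R)-1-[methyl(prop-2-en-1-yl)amino]prop-2-en-1-yl}phenol | C=C[C@@H](N(C)CC=C)c1c(O)cc(OCc2ccccc2)c(OC)c1OCc1ccccc1 | intermediate
11 | N-{(1R)-1-[2,4-bis(benzyloxy)-6-hydroxy-3-methoxyphenyl]prop-2-en-1-yl}-N-methylprop-2-en-1-aminium 4-methylbenzenesulfonate | C=C[C@@H]([NH+](C)CC=C)c1c(O)cc(OCc2ccccc2)c(OC)c1OCc1ccccc1.Cc1ccc(S(=O)(=O)[O-])cc1 | intermediate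
12 | (2R)-2-[2,4-bis(benzyloxy)-6-hydroxy-3-methoxyphenyl]-1-methyl-2,5-dihydro-1H-pyrrol-1-ium 4-methylbenzenesulfonate | C[NH+]1CC=C[C@@H]1c1c(O)cc(OCc2ccccc2)c(OC)c1OCc1ccccc1.Cc1ccc(S(=O)(=O)[O-])cc1 | intermediate
13 | 3,5-bis(benzyloxy)-4-methoxy-2-[(2R)-1-methylpyrrolidin-2-yl]phenol | CN1CCC[C@@H]1c1c(O)cc(OCc2ccccc2)c(OC)c1OCc1ccccc1 | intermediate
14 | 1-{4,6-bis(benzyloxy)-2-hydroxy-5-methoxy-3-[(2R)-1-methylpyrrolidin-2-yl]phenyl}ethan-1-one | CC(=O)c1c(O)c([C@H]2CCCN2C)c(OCc2ccccc2)c(OC)c1OCc1ccccc1 | intermediate
15 | 4-(benzyloxy)benzoyl chloride | O=C(Cl)c1ccc(OCc2ccccc2)cc1 | starting material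
16 | 1-{4,6-bis(benzyloxy)-2-hydroxy-5-methoxy-3-[(2R)-1-methylpyrrolidin-2-yl]phenyl}-3-[4-(benzyloxy)phenyl]propane-1,3-dione | O=C(CC(=O)c1ccc(OCc2ccccc2)cc1)c1c(O)c([C@H]2CCCN2C)c(OCc2ccccc2)c(OC)c1OCc1ccccc1 | intermediate
17 | 5,7-bis(benzyloxy)-2-[4-(benzyloxy)phenyl]-6-methoxy-8-[(2R)-1-methylpyrrolidin-2-yl]-4H-chromen-4-one | COc1c(OCc2ccccc2)c([C@H]2CCCN2C)c2oc(-c3ccc(OCc4ccccc4)cc3)cc(=O)c2c1OCc1ccccc1 | intermediate
18 | 5,7-dihydroxy-2-(4-hydroxyphenyl)-6-methoxy-8-[(2R)-1-methylpyrrolidin-2-yl]-4H-chromen-4-one | COc1c(O)c([C@H]2CCCN2C)c2oc(-c3ccc(O)cc3)cc(=O)c2c1O | target

## Step count and least certain steps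

Total step count: 12. Longest linear sequence: 12 steps (1 to 18); 8, 9 and 15 are used as purchased.

**Step 6 (key step).** The most likely failure is erosion of facial selectivity. The aldehyde is electron-rich and substituted on both ortho positions, so iminium formation and vinyl transfer should be slow, and the unsubstituted vinyl group migrates less readily than an aryl-substituted alkenyl group. This gives the uncatalysed transfer from boron that carries no chiral diol more time to compete. The fallback gives up catalytic induction for resolution. It sets out from 7 (with 8 and 9): the three-component reaction is run without the diol, warm in toluene or in hexafluoro-2-propanol, to give the racemic allylic amine F1. This is crystallised with one antipode of O,O'-di-p-toluoyltartaric acid (chosen for the drawn configuration of the amine) to give the diastereomerically pure hydrogen tartrate salt F2. Treatment with aqueous base then liberates the (R)-amine, and the fallback comes back to the route at 10.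

**Step 9.** Two processes threaten this step. The first is loss of the C5 benzyl group through Lewis-acid chelation next to the new carbonyl, which would free a second ortho hydroxyl and remove the regiochemical control of step 11. The second is ionisation of the Lewis-acid-complexed C2'–N1' bond while the C8a hydroxyl is free, which would erode the configuration. The fallback avoids Lewis acids altogether. It sets out from 13: magnesium-mediated ortho-formylation (MgCl2, Et3N, paraformaldehyde), the reaction already used in step 5, gives the salicylaldehyde F5. Addition of MeMgBr (excess, THF, 0 °C) gives the benzylic carbinol F6 as a mixture at the new carbinol carbon. Oxidation with MnO2 in CH2Cl2 then returns to the route at 14, at the cost of two extra steps.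

**Step 7.** Ruthenium hydrides formed from the catalyst may move the new double bond into conjugation with nitrogen, which would erase C2'. The protonated allylic and benzylic C2'–N1' bond may also ionise with help from the free C8a hydroxyl. The fallback masks that hydroxyl. It sets out from 10: acetylation (Ac2O, Et3N, DMAP) gives the aryl acetate F3, in which the ortho-quinone methide pathway is blocked. Metathesis of its tosylate salt under the conditions of step 7 gives the pyrroline acetate F4. Methanolysis (K2CO3, MeOH) and salt formation with TsOH bring the material back to the route at 12.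

**Step 12.** The risk is over-reduction once the benzyl ethers have gone: hydrogenolysis of the benzylic C2'–N1' bond, which would open the pyrrolidine, or saturation of C2=C3. The fallback replaces hydrogenolysis by Lewis-acid dealkylation. It sets out from 17 and uses BCl3 with pentamethylbenzene as cation scavenger in CH2Cl2 at −78 °C, which should cleave aryl benzyl ethers much faster than the aryl methyl ether. It ends directly at 18 and passes through no new compound (F0).

## Further compounds

F1 | step 6 | racemic 3,5-bis(benzyloxy)-4-methoxy-2-{1-[methyl(prop-2-en-1-yl)amino]prop-2-en-1-yl}phenol | C=CC(N(C)CC=C)c1c(O)cc(OCc2ccccc2)c(OC)c1OCc1ccccc1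
F2 | step 6 | N-{(1R)-1-[2,4-bis(benzyloxy)-6-hydroxy-3-methoxyphenyl]prop-2-en-1-yl}-N-methylprop-2-en-1-aminium hydrogen O,O'-di-p-toluoyltartrate (tartrate as a single enantiomer, its stereochemistry not shown) | C=C[C@@H]([NH+](C)CC=C)c1c(O)cc(OCc2ccccc2)c(OC)c1OCc1ccccc1.Cc1ccc(cc1)C(=O)OC(C(OC(=O)c1ccc(C)cc1)C(O)=O)C([O-])=O
F3 | step 7 | 3,5-bis(benzyloxy)-4-methoxy-2-{(1R)-1-[methyl(prop-2-en-1-yl)amino]prop-2-en-1-yl}phenyl acetate | C=C[C@@H](N(C)CC=C)c1c(OC(C)=O)cc(OCc2ccccc2)c(OC)c1OCc1ccccc1
F4 | step 7 | 3,5-bis(benzyloxy)-4-methoxy-2-[(2R)-1-methyl-2,5-dihydro-1H-pyrrol-2-yl]phenyl acetate | CN1CC=C[C@@H]1c1c(OC(C)=O)cc(OCc2ccccc2)c(OC)c1OCc1ccccc1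
F5 | step 9 | 4,6-bis(benzyloxy)-2-hydroxy-5-methoxy-3-[(2R)-1-methylpyrrolidin-2-yl]benzaldehyde | O=Cc1c(O)c([C@H]2CCCN2C)c(OCc2ccccc2)c(OC)c1OCc1ccccc1
F6 | step 9 | 1-{4,6-bis(benzyloxy)-2-hydroxy-5-methoxy-3-[(2R)-1-methylpyrrolidin-2-yl]phenyl}ethan-1-ol | CC(O)c1c(O)c([C@H]2CCCN2C)c(OCc2ccccc2)c(OC)c1OCc1ccccc1
F0 | step 12 | none | none
A1 | alternative 1 | tert-butyl (2R)-2-[4-ethoxy-2-hydroxy-3-methoxy-6-(triisopropylsilyloxy)phenyl]pyrrolidine-1-carboxylate | CCOc1cc(O[Si](C(C)C)(C(C)C)C(C)C)c([C@H]2CCCN2C(=O)OC(C)(C)C)c(O)c1OC
A2 | alternative 1 | tert-butyl (2R)-2-[(triisopropylsilyloxy)ethynyl]pyrrolidine-1-carboxylate | CC(C)[Si](OC#C[C@H]1CCCN1C(=O)OC(C)(C)C)(C(C)C)C(C)C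
A3 | alternative 1 | 3-ethoxy-4-methoxycyclobut-2-en-1-one (racemic) | CCOC1=CC(=O)C1OC
A4 | alternative 1 | D-proline | OC(=O)[C@H]1CCCN1
A5 | alternative 2 | tert-butyl (2R)-2-[2,4-bis(benzyloxy)-6-hydroxy-3-methoxyphenyl]pyrrolidine-1-carboxylate | COc1c(OCc2ccccc2)cc(O)c([C@H]2CCCN2C(=O)OC(C)(C)C)c1OCc1ccccc1
A6 | alternative 2 | tert-butyl N-{4-[2,4-bis(benzyloxy)-6-hydroxy-3-methoxyphenyl]-4-hydroxybutyl}carbamate (racemic) | COc1c(OCc2ccccc2)cc(O)c(C(O)CCCNC(=O)OC(C)(C)C)c1OCc1ccccc1
A7 | alternative 3 | 5,7-bis(benzyloxy)-2-[4-(benzyloxy)phenyl]-6-methoxy-8-[(2R)-1-methylpyrrolidin-2-yl]-4H-chromen-4-one | COc1c(OCc2ccccc2)c([C@H]2CCCN2C)c2oc(-c3ccc(OCc4ccccc4)cc3)cc(=O)c2c1OCc1ccccc1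
A8 | alternative 3 | 3,5-bis(benzyloxy)-4-methoxy-2-[(2R)-1-methylpyrrolidin-2-yl]-6-[2-(triphenyl-λ5-phosphanylidene)acetyl]phenyl 4-(benzyloxy)benzoate | O=C(C=P(c1ccccc1)(c1ccccc1)c1ccccc1)c1c(OC(=O)c2ccc(OCc3ccccc3)cc2)c([C@H]2CCCN2C)c(OCc2ccccc2)c(OC)c1OCc1ccccc1
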